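You read these flasks at 15 min, so ask how many lifetimes of substrate fit into that time.

| flask | substrate | free catalyst | remark | time |
|---|---|---|---|---|
| ochre | 0.050 M | 0.052 mol% | run made earlier |  |
| amber | 0.050 M | 0.64 mol% | run made earlier |  |
| birch | 0.050 M | 0.8 mol% |  | 15 min |
| alder | 0.050 M | 0.3 mol% |  | 15 min |
| oak | 0.050 M | 0.22 mol% |  | 15 min |
| larch | 0.050 M | 0.4 mol% |  | 15 min |
| maple | 0.050 M | 0.15 mol% |  | 15 min |
| ash | 0.050 M | 0.08 mol% |  | 15 min |

- ochre (time / min: target / %, substrate / %): 2.00: 7, 88; 5.00: 8, 74; 10.0: 20, 54; 15.0: 22, 40
- amber (time / min: target / %, substrate / %): 2.00: 43, 56; 5.00: 71, 19; 10.0: 86, 3; 15.0: 92, 0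

(each reading ± 2 percentage points)

1. the flasks by amount of target, in percent of the substrate charged, highest first, at 15 min (birch / alder / oak / larch / maple / ash)
2. the amount of target, in percent of the substrate charged of the flask you put first, at 15 min
3. the amount of target, in percent of the substrate charged of the flask you put last, at 15 min

- percent here means substrate units held: one homo dimer counts as two
- what is said of target includes crystals
- crystals is a solid; its amount is given per volume of the solution
- on the list of suspects stand: substrate + free catalyst -> catalyst intermediate A; catalyst intermediate A -> catalyst intermediate B; catalyst intermediate B <-> free catalyst + target; 2 substrate -> homo dimer; crystals <-> target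

Amber kept 56 % of its substrate at 2.00 min, which is 0.580 lifetimes of a pseudo-first-order loss. Let that count grow with loading and with time. For birch at the reading it becomes 5.44: this is the lifetime count, the number of substrate lifetimes the catalytic path gets before you read. For ash it is 0.544. If the count were enough, [substrate] would stand at exp(−count) of its charge and the rest would be target.

Test that on ochre, whose count is 0.353. It predicts 70.3 % substrate, but the last reading shows 40 %, beside 22 % target. So one number is not enough: 38 percentage points are missing in ochre and 8 points in amber, presumably as homo dimer.

I reckon the two ends differently. Birch, like amber, has a large count, so I scale amber's missing share down by loading to 6.40 %, which leaves 93.2 % target. Ash, like ochre, has a small count, so I scale ochre's target up by loading to 33.8 %, from a reading that carries 2 points. The count climbs with loading, so I rank birch, larch, alder, oak, maple, ash.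

The forecast gives birch > larch > alder > oak > maple > ash, with 93 % for birch and 31 % for ash, below my ash figure, and says “Target rises steadily with loading, so the order follows catalyst charge”.

The flasks give birch > larch > alder > oak > maple > ash, with birch at 93.3 % and ash at 34.7 %.

    substrate + free catalyst → catalyst intermediate A (k = 2100 /M/min)
    catalyst intermediate A → catalyst intermediate B (k = 70.0 /min)
    catalyst intermediate B ⇌ free catalyst + target (K = 0.0470 M, k = 1100 /min)
    2 substrate → homo dimer (k = 0.480 /M/min)
    crystals ⇌ target, rate k5*(cs5 - [target]) while solid is left; crystals form when [target] > cs5 (solubility = 35.0 mM, k = 2.20 /min)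

Cut to 4.0 min, birch's count of 5.44 becomes 1.45, which predicts 23.5 % substrate, and that stopped flask holds 20.7 %. In birch the catalytic cycle and the dimerisation ran while substrate lasted: at 7.50 min there stood 4.46 % substrate, 89.0 % target and the 6.17 % homo dimer still found at 15.0 min. Crystals then went on growing from 17.8 % to 23.3 % at 15.0 min, when the catalyst stood as 57.2 % free catalyst, 42.7 % catalyst intermediate B and 0.109 % catalyst intermediate A.

The earlier runs and the new flask stem from a simulated flask with made-up constants, and the scatter is random.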